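With everything charged, step 1 makes new target at 0.200 /s per target, faster than steps 3 and 4 together destroy it at 0.156 /s, and we follow that narrow margin.

    substrate + coupling partner + target → 2 target (k1 = 21.1 /M²/s)
    substrate + coupling partner → target (k2 = 5.74 × 10⁻⁴ /M/s)
    substrate + target → side product (k3 = 1.07 /M/s)
    target → over-reaction product (k4 = 0.0488 /s)

common to all: time 3.0 min
- maple: substrate 0.10 M; coupling partner 0.950 equiv (fed, over 2.0 min); all else is in the flask from the start; the feed brings no volume worth counting
- oak: substrate 0.10 M; coupling partner 0.950 equiv (fed, over 12 s); all else is in the flask from the start; the feed brings no volume worth counting
- cedar: substrate 0.10 M; coupling partner 0.950 equiv; everything together at the start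
- birch: substrate 0.10 M (fed, over 2.0 min); coupling partner 0.950 equiv; all else is in the flask from the start; the feed brings no volume worth counting

- in percentages every species weighs as the substrate in it: one side product counts as two
- run time (maple): 3.0 min

* the flask that comes out highest in share of target in target plus side product, or "all alike" when all lie within 1.5 percentage points (maple / oak / cedar / birch / all alike)
* share of target in target plus side product at the end, maple
* share of target in target plus side product at the end, oak
* share of target in target plus side product at the end, cedar
* share of target in target plus side product at the end, birch

The ratio of those rates is 1.29; we call it the gain, the new targets made per target destroyed. Step 1 spends one coupling partner for each target it makes, so we keep the ledger of coupling partner, in fractions of the substrate charge. Each unit spent books one target, and of each unit spent a part 0.225 stays as target at the start. Destroyed target goes to side product in the part 0.687, taking a second substrate, and otherwise to over-reaction product.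

With substrate held at its charge, the gain reaches 1 when 0.738 equiv of coupling partner stands, so 0.212 is spent. That spending leaves 0.643 of the substrate. Going round again with this amount, the crossing comes after 0.0832. The rounds straddle the answer, so we take their middle, 0.147.

The books at the crossing, taking the kept part to fall evenly to zero, read: target 0.0164, side product 0.0900, over-reaction product 0.0409, coupling partner unspent 0.803, which closes at 0.950. Side product counts double, so the share there is 8.36%.

Maple's feed reaches the critical amount at 1.55 min, birch's at 1.04 min. The run-up from seed by step 2 takes, by our estimate, about 0.997 min. So we expect maple nearest the crossing at the stop, with 2.55 min, near our share; birch lower; cedar and oak far lower.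

The forecast put maple first, with maple 6%, oak 2.2%, cedar 1.9%, birch 5%, reasoning that “Feeding delays ignition so the 3-minute stop catches maple and birch near the target peak”.

The simulation puts maple first: maple 11.6%, oak 1.82%, cedar 1.53%, birch 9.19%. Maple stands 3.2 percentage points above our share, and the gain from its end amounts reads 1.02. A neighbour of maple charged with 0.380 equiv of coupling partner, all else held, has with its whole charge in a gain of 0.515, so we reckon it no run-up. Its target should rest at the seed divided by the loss rate and by one minus the gain, 0.0288%. At the stop that flask holds target 0.0281%, side product 0.579%, and a share of 4.62%.

Its constants are made up.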